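**Plan**

- Retrosynthesis: remove the silyl group from the tertiary alcohol; cut O1–C2 and C3–C4 of the chroman (ortho-quinone methide plus methallyl alkene); cut the C6–methallyl bond (enol triflate coupling), the side-chain C–OH (alkene hydration) and the C5–CH2 bond (C-allylation of a 1,3-dione); cut C3–C3a of the cyclopentane (enolate alkylation) and C7a–C1 (conjugate addition).
- Forward: the purchased cyclohexenone becomes the six-membered carbocycle, the cyclopentane is fused on by ring-closing alkylation, the ketone is advanced to the 4,6-dione, C5 and C6 are substituted, and the dihydropyran ring is closed last onto the purchased aromatic ring.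
- Stereochemistry: C7a from a copper-catalysed asymmetric conjugate addition; C3a cis to it by the geometry of the five-membered ring closure; C2 from a chiral Brønsted acid in the cycloaddition, after which any minor hydrindane enantiomer is a separable diastereomer.
- Enabling feature: chroman atoms O1–C8a–C4a–C4 are a masked ortho-quinone methide and C3–C2 a 1,1-disubstituted alkene whose substituted carbon becomes the quaternary, oxygen-bearing C2, so the dihydropyran ring is a formal [4+2] adduct.

Key step: step 13

Assumption: the sense of induction of the two chiral catalysts (steps 1 and 13) is not predicted here; in each case the catalyst enantiomer that gives the drawn configuration is to be chosen after a test reaction.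
Numbering: hydrindane C3a carries the methyl next to the C4 carbonyl, C7a the methyl next to C7H2; chroman O1, C2 to C8a.

**Step 1**
Reactants: 1 3-methylcyclohex-2-en-1-one; 2 (3-bromopropoxy)(tert-butyl)dimethylsilane
Product: 5 (2RS,3R)-3-[3-(tert-butyldimethylsilyloxy)propyl]-2,3-dimethylcyclohexan-1-one, via Grignard reagent 3 (not isolated), via bromomagnesium enolate 4 (not isolated)
Conditions: Mg, Et2O (2 to 3); Cu(OTf)2 (3 mol%), chiral C2-symmetric imidazolinium salt (NHC precursor, 4 mol%), Et2O, 0 °C, slow addition of 1; then MeI, DMPU, 0 °C → rt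
Reagents that add atoms: iodomethane, CI
Why: Copper–NHC-catalysed asymmetric conjugate addition of an alkyl Grignard reagent to a β-methyl cyclohexenone sets the quaternary C3 (future C7a) under catalyst control, and the regio-defined magnesium enolate is C-methylated in the same flask (conjugate addition–enolate alkylation); the C2 configuration is irrelevant because C2 is re-enolised in step 3.

**Step 2**
Reactants: 5 (2RS,3R)-3-[3-(tert-butyldimethylsilyloxy)propyl]-2,3-dimethylcyclohexan-1-one
Product: 6 (2RS,3R)-3-(3-bromopropyl)-2,3-dimethylcyclohexan-1-one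
Conditions: Ph3PBr2, CH2Cl2, 0 °C → rt
Reagents that add atoms: triphenylphosphine dibromide, BrP(Br)(c1ccccc1)(c1ccccc1)c1ccccc1
Why: Triphenylphosphine dibromide converts primary silyl ethers directly into alkyl bromides (Appel-type deoxybromination) and should leave the ketone untouched at room temperature.

**Step 3**
Reactants: 6 (2RS,3R)-3-(3-bromopropyl)-2,3-dimethylcyclohexan-1-one
Product: 7 (3aS,7aS)-3a,7a-dimethyloctahydro-4H-inden-4-one
Conditions: KOtBu, t-BuOH/THF, 0 °C → rt
Reagents that add atoms: none
Why: Intramolecular enolate alkylation (5-exo-tet) under equilibrating conditions, in which only the C2 enolate can reach the bromide through a five-membered transition state and the three-carbon tether can only deliver to the face it is attached to, so the new quaternary C3a is necessarily cis to the C7a methyl.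

**Step 4**
Reactants: 7 (3aS,7aS)-3a,7a-dimethyloctahydro-4H-inden-4-one
Product: 8 (3aS,7aS)-3a,7a-dimethyl-1,2,3,3a,7,7a-hexahydro-4H-inden-4-one
Conditions: IBX, DMSO/fluorobenzene, 75 °C
Reagents that add atoms: none
Why: IBX-mediated α,β-dehydrogenation of a ketone; C3a is quaternary, so unsaturation can only develop at C5–C6, and the quaternary C7a rules out over-oxidation to a dienone.

**Step 5**
Reactants: 8 (3aS,7aS)-3a,7a-dimethyl-1,2,3,3a,7,7a-hexahydro-4H-inden-4-one
Product: 9 (3aS,7aS)-5,6-epoxy-3a,7a-dimethyloctahydro-4H-inden-4-one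
Conditions: 30% H2O2, NaOH (cat.), MeOH, 0 °C → rt
Reagents that add atoms: hydrogen peroxide, OO
Why: Weitz–Scheffer nucleophilic epoxidation of an enone at an unhindered β-carbon; the epoxide configuration is inconsequential because both carbons lose it in the following steps.

**Step 6**
Reactants: 9 (3aS,7aS)-5,6-epoxy-3a,7a-dimethyloctahydro-4H-inden-4-one
Product: 10 (3aS,7aS)-3a,7a-dimethyl-2,3,3a,7a-tetrahydro-1H-indene-4,6(5H,7H)-dione
Conditions: Pd(PPh3)4 (5 mol%), dppe (5 mol%), toluene, 110 °C
Reagents that add atoms: none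
Why: Palladium(0)-catalysed isomerisation of an α,β-epoxy ketone to a β-diketone (opening at the Cα–O bond, β-hydride elimination from C6, tautomerisation), which leaves the quaternary stereocentres untouched.

**Step 7**
Reactants: 10 (3aS,7aS)-3a,7a-dimethyl-2,3,3a,7a-tetrahydro-1H-indene-4,6(5H,7H)-dione; 11 3-chloro-2-methylprop-1-ene
Product: 12 (3aS,7aS)-3a,7a-dimethyl-5-(2-methylprop-2-en-1-yl)-2,3,3a,7a-tetrahydro-1H-indene-4,6(5H,7H)-dione
Conditions: Pd(PPh3)4 (2 mol%), K2CO3, THF, 50 °C, 11 as limiting reagent
Reagents that add atoms: none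
Why: Tsuji–Trost C-allylation of a cyclic 1,3-dione, in which the soft enolate attacks the π-methallyl palladium complex at C5 and any O-allylated enol ether re-ionises and funnels to the C-alkylated product.

**Step 8**
Reactants: 12 (3aS,7aS)-3a,7a-dimethyl-5-(2-methylprop-2-en-1-yl)-2,3,3a,7a-tetrahydro-1H-indene-4,6(5H,7H)-dione
Product: 13 (3aS,7aS)-3a,7a-dimethyl-5-(2-methylprop-2-en-1-yl)-4-oxo-2,3,3a,4,7,7a-hexahydro-1H-inden-6-yl trifluoromethanesulfonate
Conditions: Tf2O, pyridine, CH2Cl2, −78 → 0 °C
Reagents that add atoms: trifluoromethanesulfonic anhydride, O=S(=O)(OS(=O)(=O)C(F)(F)F)C(F)(F)F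
Why: O-Triflation of the 2-alkyl-1,3-dione should occur at the C6 oxygen, remote from the quaternary C3a, as in the known regioselective O-functionalisation of 4,4-disubstituted cyclohexane-1,3-diones, leaving the hindered C4 carbonyl as the ketone.

**Step 9**
Reactants: 13 (3aS,7aS)-3a,7a-dimethyl-5-(2-methylprop-2-en-1-yl)-4-oxo-2,3,3a,4,7,7a-hexahydro-1H-inden-6-yl trifluoromethanesulfonate
Product: 14 (3aS,7aS)-5-(2-hydroxy-2-methylpropyl)-3a,7a-dimethyl-4-oxo-2,3,3a,4,7,7a-hexahydro-1H-inden-6-yl trifluoromethanesulfonate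
Conditions: Co(acac)2 (20 mol%), PhSiH3, O2 (1 atm), THF, rt
Reagents that add atoms: dioxygen, O=O
Why: Mukaiyama hydration (cobalt hydride hydrogen-atom transfer, then O2 trapping) is Markovnikov-selective for the electron-rich 1,1-disubstituted alkene and should ignore the tetrasubstituted, electron-poor triflyloxy enone; running it before step 11 is what distinguishes the two methallyl groups.

**Step 10**
Reactants: 14 (3aS,7aS)-5-(2-hydroxy-2-methylpropyl)-3a,7a-dimethyl-4-oxo-2,3,3a,4,7,7a-hexahydro-1H-inden-6-yl trifluoromethanesulfonate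
Product: 15 (3aS,7aS)-3a,7a-dimethyl-5-[2-methyl-2-(triethylsilyloxy)propyl]-4-oxo-2,3,3a,4,7,7a-hexahydro-1H-inden-6-yl trifluoromethanesulfonate
Conditions: TESOTf, 2,6-lutidine, CH2Cl2, −78 → 0 °C
Reagents that add atoms: triethylsilyl trifluoromethanesulfonate, CC[Si](CC)(CC)OS(=O)(=O)C(F)(F)F
Why: Silylation of a tertiary alcohol with a silyl triflate and a hindered base, which stops the hydroxyl from displacing the vinylogous acyl triflate and later shields it from the quinone methide.

**Step 11**
Reactants: 15 (3aS,7aS)-3a,7a-dimethyl-5-[2-methyl-2-(triethylsilyloxy)propyl]-4-oxo-2,3,3a,4,7,7a-hexahydro-1H-inden-6-yl trifluoromethanesulfonate; 16 tributyl(2-methylprop-2-en-1-yl)stannane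
Product: 17 (3aS,7aS)-3a,7a-dimethyl-6-(2-methylprop-2-en-1-yl)-5-[2-methyl-2-(triethylsilyloxy)propyl]-1,2,3,3a,7,7a-hexahydro-4H-inden-4-one
Conditions: Pd(PPh3)4 (5 mol%), LiCl, THF, 65 °C
Reagents that add atoms: none
Why: Stille coupling of a β-triflyloxy enone with an allylstannane under neutral conditions installs the methallyl group at C6 without 1,2-addition to the ketone or base-induced migration of the skipped double bond into conjugation.

**Step 12**
Reactants: 18 4-methoxy-2-methylphenol
Product: 19 2-(hydroxymethyl)-4-methoxy-6-methylphenol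
Conditions: 37% aq. CH2O, NaOH, H2O, rt
Reagents that add atoms: formaldehyde, C=O
Why: Base-mediated ortho-hydroxymethylation of a phenoxide with formaldehyde (Lederer–Manasse reaction); the para position is blocked by methoxy and only one ortho position is free.

**Step 13**
Reactants: 19 2-(hydroxymethyl)-4-methoxy-6-methylphenol; 17 (3aS,7aS)-3a,7a-dimethyl-6-(2-methylprop-2-en-1-yl)-5-[2-methyl-2-(triethylsilyloxy)propyl]-1,2,3,3a,7,7a-hexahydro-4H-inden-4-one
Product: 21 (3aS,7aS)-6-{[(2R)-6-methoxy-2,8-dimethyl-3,4-dihydro-2H-chromen-2-yl]methyl}-3a,7a-dimethyl-5-[2-methyl-2-(triethylsilyloxy)propyl]-1,2,3,3a,7,7a-hexahydro-4H-inden-4-one, via ortho-quinone methide 20 (not isolated)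
Conditions: chiral confined imidodiphosphorimidate Brønsted acid (5 mol%), 5 Å MS, CHCl3, 0 °C → rt, 19 (2.5 equiv) added slowly
Reagents that add atoms: none
Why: Proposed new method: the confined chiral acid dehydrates 19 to ortho-quinone methide 20 and holds it as a hydrogen-bonded o-hydroxybenzyl cation equivalent, whose exocyclic CH2 is attacked by the terminal carbon of the methallyl group of 17 to give a tertiary cation at the future C2 that collapses with the phenolic oxygen inside the same ion pair (asynchronous inverse-electron-demand oxa-[4+2], C3–C4 first, then O1–C2); the closest known reactions are thermal ortho-quinone methide cycloadditions with 1,1-disubstituted alkenes and chiral Brønsted acid-catalysed [4+2] reactions of such methides with styrenes and enol ethers. The dihydropyran ring closes by intermolecular [4+2] annulation, its last bond being the six-membered C–O closure of the phenol oxygen onto the tertiary cation. The new stereocentre C2 is set by the chiral counter-anion, which must tell the alkene faces apart by the size difference between CH3 and the CH2-hydrindenone arm, because the hydrindane centres are too remote to bias it. Regioselectivity (oxygen on the substituted carbon) follows from the Markovnikov tertiary cation, and chemoselectivity from the only other C=C being the tetrasubstituted, electron-poor enone alkene, while the silyl ether keeps the tertiary alcohol from adding to 20. Slow addition of 19 keeps the concentration of 20 low and should suppress its oligomerisation.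

**Step 14**
Reactants: 21 (3aS,7aS)-6-{[(2R)-6-methoxy-2,8-dimethyl-3,4-dihydro-2H-chromen-2-yl]methyl}-3a,7a-dimethyl-5-[2-methyl-2-(triethylsilyloxy)propyl]-1,2,3,3a,7,7a-hexahydro-4H-inden-4-one
Product: 22 (3aS,7aS)-5-(2-hydroxy-2-methylpropyl)-6-{[(2R)-6-methoxy-2,8-dimethyl-3,4-dihydro-2H-chromen-2-yl]methyl}-3a,7a-dimethyl-1,2,3,3a,7,7a-hexahydro-4H-inden-4-one
Conditions: HF·pyridine, pyridine, THF, 0 °C → rt
Reagents that add atoms: none
Why: Fluoride-mediated cleavage of a triethylsilyl ether under buffered conditions that should neither dehydrate the γ-hydroxy enone nor ionise the chroman C2–O bond; no stereocentre is touched.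

**Compound list**

1 | 3-methylcyclohex-2-en-1-one | CC1=CC(=O)CCC1 | starting material
2 | (3-bromopropoxy)(tert-butyl)dimethylsilane | CC(C)(C)[Si](C)(C)OCCCBr | starting material
3 | [3-(tert-butyldimethylsilyloxy)propyl]magnesium bromide | CC(C)(C)[Si](C)(C)OCCC[Mg]Br | intermediate
4 | bromomagnesium (3R)-3-[3-(tert-butyldimethylsilyloxy)propyl]-3-methylcyclohex-1-en-1-olate | CC(C)(C)[Si](C)(C)OCCC[C@@]1(C)CCCC(O[Mg]Br)=C1 | intermediate
5 | (2RS,3R)-3-[3-(tert-butyldimethylsilyloxy)propyl]-2,3-dimethylcyclohexan-1-one (C2 epimers) | CC(C)(C)[Si](C)(C)OCCC[C@@]1(C)CCCC(=O)C1C | intermediate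
6 | (2RS,3R)-3-(3-bromopropyl)-2,3-dimethylcyclohexan-1-one (C2 epimers) | BrCCC[C@@]1(C)CCCC(=O)C1C | intermediate
7 | (3aS,7aS)-3a,7a-dimethyloctahydro-4H-inden-4-one (cis-fused) | O=C1[C@@]2(C)CCC[C@@]2(C)CCC1 | intermediate
8 | (3aS,7aS)-3a,7a-dimethyl-1,2,3,3a,7,7a-hexahydro-4H-inden-4-one | O=C1[C@@]2(C)CCC[C@@]2(C)CC=C1 | intermediate
9 | (3aS,7aS)-5,6-epoxy-3a,7a-dimethyloctahydro-4H-inden-4-one (epoxide configuration not assigned) | O=C1[C@@]2(C)CCC[C@@]2(C)CC2OC12 | intermediate
10 | (3aS,7aS)-3a,7a-dimethyl-2,3,3a,7a-tetrahydro-1H-indene-4,6(5H,7H)-dione | O=C1[C@@]2(C)CCC[C@@]2(C)CC(=O)C1 | intermediate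
11 | 3-chloro-2-methylprop-1-ene | CC(=C)CCl | starting material
12 | (3aS,7aS)-3a,7a-dimethyl-5-(2-methylprop-2-en-1-yl)-2,3,3a,7a-tetrahydro-1H-indene-4,6(5H,7H)-dione (enolised; C5 not a fixed centre) | O=C1[C@@]2(C)CCC[C@@]2(C)CC(=O)C1CC(C)=C | intermediate
13 | (3aS,7aS)-3a,7a-dimethyl-5-(2-methylprop-2-en-1-yl)-4-oxo-2,3,3a,4,7,7a-hexahydro-1H-inden-6-yl trifluoromethanesulfonate | O=C1[C@@]2(C)CCC[C@@]2(C)CC(OS(=O)(=O)C(F)(F)F)=C1CC(C)=C | intermediate
14 | (3aS,7aS)-5-(2-hydroxy-2-methylpropyl)-3a,7a-dimethyl-4-oxo-2,3,3a,4,7,7a-hexahydro-1H-inden-6-yl trifluoromethanesulfonate | O=C1[C@@]2(C)CCC[C@@]2(C)CC(OS(=O)(=O)C(F)(F)F)=C1CC(C)(C)O | intermediate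
15 | (3aS,7aS)-3a,7a-dimethyl-5-[2-methyl-2-(triethylsilyloxy)propyl]-4-oxo-2,3,3a,4,7,7a-hexahydro-1H-inden-6-yl trifluoromethanesulfonate | O=C1[C@@]2(C)CCC[C@@]2(C)CC(OS(=O)(=O)C(F)(F)F)=C1CC(C)(C)O[Si](CC)(CC)CC | intermediate
16 | tributyl(2-methylprop-2-en-1-yl)stannane | CCCC[Sn](CCCC)(CCCC)CC(C)=C | starting material
17 | (3aS,7aS)-3a,7a-dimethyl-6-(2-methylprop-2-en-1-yl)-5-[2-methyl-2-(triethylsilyloxy)propyl]-1,2,3,3a,7,7a-hexahydro-4H-inden-4-one | CC(=C)CC1=C(CC(C)(C)O[Si](CC)(CC)CC)C(=O)[C@@]2(C)CCC[C@@]2(C)C1 | intermediate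
18 | 4-methoxy-2-methylphenol | COc1ccc(O)c(C)c1 | starting material
19 | 2-(hydroxymethyl)-4-methoxy-6-methylphenol | COc1cc(C)c(O)c(CO)c1 | intermediate
20 | 4-methoxy-2-methyl-6-methylidenecyclohexa-2,4-dien-1-one (ortho-quinone methide) | COC1=CC(=C)C(=O)C(C)=C1 | intermediate
21 | (3aS,7aS)-6-{[(2R)-6-methoxy-2,8-dimethyl-3,4-dihydro-2H-chromen-2-yl]methyl}-3a,7a-dimethyl-5-[2-methyl-2-(triethylsilyloxy)propyl]-1,2,3,3a,7,7a-hexahydro-4H-inden-4-one | COc1cc(C)c2c(c1)CC[C@](C)(CC1=C(CC(C)(C)O[Si](CC)(CC)CC)C(=O)[C@@]3(C)CCC[C@@]3(C)C1)O2 | intermediate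
22 | (3aS,7aS)-5-(2-hydroxy-2-methylpropyl)-6-{[(2R)-6-methoxy-2,8-dimethyl-3,4-dihydro-2H-chromen-2-yl]methyl}-3a,7a-dimethyl-1,2,3,3a,7,7a-hexahydro-4H-inden-4-one (CNP0224132.1) | COc1cc(C)c2c(c1)CC[C@](C)(CC1=C(CC(C)(C)O)C(=O)[C@@]3(C)CCC[C@@]3(C)C1)O2 | target

**Step count**

Total step count: 14. Longest linear sequence: 13 steps (steps 1 to 11, then 13 and 14); step 12 is a one-step side branch.

**Steps most likely to fail**

1. Step 13. The chiral acid may not distinguish the two faces of the methallyl alkene, or it may instead move the skipped double bond into conjugation or strip the silyl ether before the cycloaddition occurs. Fallback with known chemistry, setting out from 17 and 19: the quinone methide is generated thermally without acid (toluene, sealed tube, about 170 °C, 19 added in portions), the classical uncatalysed cycloaddition of ortho-quinone methides with 1,1-disubstituted alkenes. Without facial control this should give 21 together with its C2 epimer, the (2S)-configured silyl ether F1. The two are diastereomers and would be separated by preparative HPLC, and the route is rejoined at 21.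

2. Step 1. C-methylation of the congested bromomagnesium enolate may be slow enough for proton transfer to scramble the enolate, giving regioisomeric and polymethylated ketones. Fallback, setting out from 1 and 2: the conjugate addition is run as before, but enolate 4 is quenched with TMSCl/Et3N and the trimethylsilyl enol ether F2 is isolated. MeLi in THF at 0 °C then cleaves F2 to the regio-defined lithium enolate F3, which is methylated with MeI (regiospecific enolate regeneration from a silyl enol ether), and the route is rejoined at 5.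

3. Step 6. After ring opening of the epoxide, the palladium enolate may fail to undergo clean β-hydride elimination, leading to reduction or dehydration back to the enone. Fallback, setting out from 8: copper-catalysed conjugate borylation (CuCl, NaOtBu, bisphosphine, B2pin2, MeOH, THF) gives the β-boryl ketone F4, which is oxidised in the same flask with sodium perborate to the β-hydroxy ketone F5. Swern oxidation of F5 then gives the dione, and the route is rejoined at 10.

**Further compounds**

F1 | step 13 | (3aS,7aS)-6-{[(2S)-6-methoxy-2,8-dimethyl-3,4-dihydro-2H-chromen-2-yl]methyl}-3a,7a-dimethyl-5-[2-methyl-2-(triethylsilyloxy)propyl]-1,2,3,3a,7,7a-hexahydro-4H-inden-4-one | COc1cc(C)c2c(c1)CC[C@@](C)(CC1=C(CC(C)(C)O[Si](CC)(CC)CC)C(=O)[C@@]3(C)CCC[C@@]3(C)C1)O2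
F2 | step 1 | tert-butyldimethyl{3-[(1R)-1-methyl-3-(trimethylsilyloxy)cyclohex-2-en-1-yl]propoxy}silane | CC(C)(C)[Si](C)(C)OCCC[C@@]1(C)CCCC(O[Si](C)(C)C)=C1
F3 | step 1 | lithium (3R)-3-[3-(tert-butyldimethylsilyloxy)propyl]-3-methylcyclohex-1-en-1-olate | CC(C)(C)[Si](C)(C)OCCC[C@@]1(C)CCCC(O[Li])=C1
F4 | step 6 | (3aS,7aS)-3a,7a-dimethyl-6-(4,4,5,5-tetramethyl-1,3,2-dioxaborolan-2-yl)octahydro-4H-inden-4-one | O=C1[C@@]2(C)CCC[C@@]2(C)CC(B3OC(C)(C)C(C)(C)O3)C1
F5 | step 6 | (3aS,7aS)-6-hydroxy-3a,7a-dimethyloctahydro-4H-inden-4-one | O=C1[C@@]2(C)CCC[C@@]2(C)CC(O)C1
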